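## The problem

The target 20 is a (2S)-5,7-dihydroxyflavanone whose C2 aryl group is itself a bicyclic ketone, an 8-hydroxy-2,2-dimethylchroman-4-one bonded through its C6. Two benzopyranone units are thus joined by one C–C bond that starts at the only stereocentre. C2 is benzylic, carries the ring oxygen O1 and lies β to the C4 carbonyl, and nothing else in the molecule can direct its formation, so its configuration must come from a chiral catalyst. The same arrangement makes it fragile: base opens ring C by retro-oxa-Michael reaction to the achiral 2'-hydroxychalcone, so the centre is best made late and followed only by neutral or mildly acidic operations. Ring A has the phloroglucinol pattern, very electron-rich, with three equivalent oxygens of which one must become O1 and two must stay as hydroxyls. Ring B adds a third phenol next to its ring oxygen, a second enolisable ketone, and a tertiary alkyl aryl ether that is vulnerable to strong Lewis acid, so the protecting groups must leave under conditions that spare all of this. The enabling feature is the constitution of ring C: C4 sits between C4a of ring A and C3, and O1 bridges C8a and C2. At the flavone oxidation level C2 and C3 are therefore the two carbons of an alkyne, C4 is one molecule of carbon monoxide, and C4a and C8a are the iodine- and hydroxyl-bearing carbons of an ortho-iodophenol. The flavone is flat, and its C2=C3 bond offers two enantiotopic faces to a hydrogenation catalyst, which separates ring construction from stereocontrol.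

## Retrosynthesis

**20 to 19.** The three phenolic O–H bonds are traced back to methoxymethyl ethers in 19. Methyl ethers would need a boron or aluminium halide at the end, which attacks ring C and the tertiary ether of ring B. Benzyl ethers would need hydrogenolysis next to the benzylic C2–O1 bond. The skeleton is unchanged; the forward reaction only has to be an acid methanolysis mild enough to leave C2 alone.

**19 to 17 through 18.** The C2–H and C3–H bonds are cut, which removes the only stereocentre and leads to the achiral flavone 17. The neighbouring cut, O1–C2, would mean a reversible oxa-Michael closure that can erode enantiopurity, whereas hydrogenation sets C2 by irreversible C–H bond formation. In the forward direction the hydrogenation is allowed to run on to the carbinol stage 18, where C2 can no longer be lost by ring opening, and both benzylic carbinols are then reoxidised to 19. The step asks for high facial selectivity from a chiral ruthenium carbene catalyst and for no hydrogenolysis.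

**17 to 3, 13 and 14.** Three bonds of ring C are cut at once: C4a–C4, C4–C3 and O1–C2. This leaves iodophenol 3, alkyne 13 and carbon monoxide 14, two benzene-level fragments of similar size and a one-carbon gas. Classical flavone closures need strong acid for cyclodehydration, which the acetals would not survive, and they build ring C in several steps. The forward reaction runs through ynone 15 and enaminone 16 and must favour CO insertion over direct alkynylation and 6-endo over 5-exo closure.

**13 to 10 and 11 through 12.** The C6–C(sp) bond of ring B is cut to aryl bromide 10 and silyl-capped acetylene 11, with 12 as the coupled product. A Sonogashira coupling and a desilylation are asked for, both compatible with the ketone and the acetal. The bromine can be carried from the very first intermediate.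

**10 to 8 through 9.** The acetal O–CH2 bond and then the O–CH3 bond are exchanged. The oxygen enters as a methyl ether, which survives bromination and ring construction but could not be removed at the end, so it is swapped on the small and robust bromochromanone 8. Phenol 9 has a single hydroxyl, so the reprotection is unambiguous.

**8 to 5 and 6 through 7, and 5 to 4.** The C2–C3 and O1–C2 bonds of the ring B pyranone are cut to ortho-hydroxyacetophenone 5 and acetone 6, with enone 7 as the ring-open intermediate. Building this ring by acid-mediated acylation of a phenol lacking the acetyl group would send the electrophile to a ring carbon meta to both the methoxy and the bromo substituent; here the acetyl group of 5 fixes the regiochemistry in advance. Cutting the C–Br bond of 5 leads to the commercial acetophenone 4, where the position para to the hydroxyl and meta to the acetyl group is the only one favoured.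

**3 to 2 to 1.** The C–I bond is cut first, then two acetal O–CH2 bonds, which leads to phloroglucinol 1. The symmetry of 1 makes the double etherification statistical, and the iodination of 2 must go ortho to the free hydroxyl rather than between the two acetal oxygens. These are the two weak points of this branch and are accepted for its brevity.

## Roads not taken

Alternative 1: The cut is the C5–C6 bond of ring A. Ring A is grown from the 6-methylpyran-2-one ring of the (S)-pyrano[4,3-b]pyran-4,5-dione A1, which would come from dehydroacetic acid A2 and the ring B aldehyde A3 by aldol condensation and oxa-Michael closure. In the key step Mg(OCH3)2 in methanol opens the lactone of A1, the freed methyl ketone carbon attacks the new ester carbonyl in a Claisen-type closure, and the cyclic triketone tautomerises to the 5,7-dihydroxyflavanone A4, one acetal cleavage from 20.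
- Merits: ring A needs no protecting group, A2 is a bulk chemical, and no pressurised CO is needed. Neither the statistical etherification of 1 nor the regiochemical question in the iodination of 2 arises. In step count and protecting-group economy this road is better than the chosen one by perhaps two or three steps.
- Weak points: C2 must already be present in A1, where O1 belongs to a vinylogous carboxylate, a far better leaving group than a phenoxide, and the key step runs in alkoxide. Retro-oxa-Michael opening and racemisation are therefore likely. An enantioselective closure to A1 has little precedent. After lactone opening the chain can also close in the aldol sense to a resorcylate-type ring.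
- Comparison: the chosen plan is longer, but it creates C2 after the last basic operation, on a substrate class for which asymmetric hydrogenation is established.

Alternative 2: The cut is O1–C8a and C4–C4a. Ring A arrives as an aryne released from the silyl aryl triflate A6, and C2, C3 and C4 come with ring B in the (S)-β-hydroxy ester A5. In the key step CsF liberates the aryne, the alkoxide of A5 adds at the aryne carbon remote from the flanking benzyloxy group, and the aryl anion formed next to that group attacks the ester. Ring C closes to the tribenzyl ether A7, already at the flavanone oxidation level.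
- Merits: the carbinol centre of A5 can be set early by well-established asymmetric ketone reduction, which is arguably more dependable than a late hydrogenation of an untested flavone; in this respect the road is better. No redox adjustment follows ring closure, and the regiochemistry of addition to 3-alkoxyarynes is well understood.
- Weak points: addition of a secondary aliphatic alkoxide to an aryne, followed by acyl capture, is much less established than the phenoxide and enolate versions. The β-alkoxide of A5 can fragment by retro-aldol reaction or eliminate. The aryl anion can be quenched by the acidic C–H bonds next to the ester or the ring B ketone before it acylates. A7 is formed in a basic fluoride medium that can open ring C, and A6 needs about four steps of its own.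
- Comparison: the chosen plan sets against the better early stereocontrol a ring-forming step with direct precedent for oxygenated ortho-iodophenols, and a stereocentre that never meets stoichiometric base.

Alternative 3: The cut is C2–C3 and O1–C8a. A hetero-Diels–Alder reaction joins aldehyde A3 to the bis-silyloxy diene A8 under a chiral titanium–BINOL Lewis acid. It closes ring C, sets C2 and, after loss of silanol, gives the tetrahydrochromenedione A9, in which ring A is latent as a 7-silyloxy cyclohexane-1,3-dione.
- Merits: the stereocentre and ring C are made in one catalytic step from an achiral aldehyde. The reaction type is well precedented for aromatic aldehydes with simple silyloxy dienes, and no high-pressure equipment is needed. In concept this is the most direct way to C2.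
- Weak points: the terminus of A8 that must bond to oxygen is fully substituted and the diene is cross-conjugated with a ring ketone. Reactivity will be low and a stepwise Mukaiyama aldol path is likely. A regiodefined preparation of A8 from a triketone is itself uncertain, and the ring B ketone of A3 competes for the Lewis acid. A9 still has to be desilylated, oxidised at C7 and aromatised while O1 is part of a vinylogous ester that opens easily.
- Comparison: the chosen plan buys ring A ready-made in 1 and needs no aromatisation. It pays for this with a separate stereodefining step.

Key step: step 9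

Assumption: the sense of induction in step 10 is taken to be set by the carbene ligand alone, so one of its two antipodes (both derive from the commercial antipodes of 1-(naphthalen-1-yl)ethylamine) gives the 2S series; which one is to be fixed on a simple flavone of known configuration before 17 is committed.

## Route

Step 1
Reactants: 1 phloroglucinol (benzene-1,3,5-triol)
Product: 2 3,5-bis(methoxymethoxy)phenol
Conditions: MOMCl (2.0 equiv), i-Pr2NEt, DMF–CH2Cl2, 0 °C → rt; chromatography
Reagents that add atoms: chloromethyl methyl ether (MOMCl), COCCl
Why: O-alkylation of a phenol with an α-chloro ether; the three hydroxyls are equivalent, so the outcome is statistical and two equivalents should make the bis-ether the main component, with the mono-ether resubmitted after separation.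

Step 2
Reactants: 2 3,5-bis(methoxymethoxy)phenol
Product: 3 2-iodo-3,5-bis(methoxymethoxy)phenol
Conditions: I2 (1.0 equiv), NaHCO3, THF–H2O, 0 °C
Reagents that add atoms: iodine, II
Why: Electrophilic aromatic iodination under buffered conditions that spare the acetals; the two equivalent carbons ortho to the free hydroxyl are statistically favoured and less hindered than the carbon between the two acetal oxygens, and the internally hydrogen-bonded ortho-iodophenol should separate easily from its isomer.

Step 3
Reactants: 4 1-(2-hydroxy-3-methoxyphenyl)ethanone
Product: 5 1-(5-bromo-2-hydroxy-3-methoxyphenyl)ethanone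
Conditions: NBS (1.0 equiv), MeCN, 0 °C → rt
Reagents that add atoms: N-bromosuccinimide, O=C1CCC(=O)N1Br
Why: Electrophilic aromatic bromination; the position para to the hydroxyl is also meta to the deactivating acetyl group, while the other free positions are ortho or para to the acetyl group and not activated by the hydroxyl.

Step 4
Reactants: 5 1-(5-bromo-2-hydroxy-3-methoxyphenyl)ethanone; 6 acetone
Product: 8 6-bromo-8-methoxy-2,2-dimethylchroman-4-one, via ring-opened enone 7 (not isolated)
Conditions: acetone (excess), pyrrolidine, EtOH, reflux
Reagents that add atoms: none
Why: Kabbe condensation: the amine mediates a crossed aldol condensation of the acetyl group with acetone to the β,β-dimethyl enone 7, and the ortho phenol closes the ring by 6-endo oxa-Michael addition, with the regiochemistry fixed by the acetyl group.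

Step 5
Reactants: 8 6-bromo-8-methoxy-2,2-dimethylchroman-4-one
Product: 9 6-bromo-8-hydroxy-2,2-dimethylchroman-4-one
Conditions: BBr3, CH2Cl2, −78 → 0 °C; then H2O
Reagents that add atoms: none
Why: Lewis-acid demethylation of an aryl methyl ether; the ring oxygen is a poorer donor because it is conjugated with the ortho carbonyl, and any ring-opened enone should reclose to the chromanone, which is the thermodynamically favoured form.

Step 6
Reactants: 9 6-bromo-8-hydroxy-2,2-dimethylchroman-4-one
Product: 10 6-bromo-8-(methoxymethoxy)-2,2-dimethylchroman-4-one
Conditions: MOMCl, i-Pr2NEt, CH2Cl2, 0 °C → rt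
Reagents that add atoms: chloromethyl methyl ether (MOMCl), COCCl
Why: O-alkylation of the only hydroxyl present; the acetal matches the ring A protecting groups so that all three phenols can be released together by mild acid.

Step 7
Reactants: 10 6-bromo-8-(methoxymethoxy)-2,2-dimethylchroman-4-one; 11 ethynyltrimethylsilane
Product: 12 8-(methoxymethoxy)-2,2-dimethyl-6-[(trimethylsilyl)ethynyl]chroman-4-one
Conditions: PdCl2(PPh3)2 (3 mol %), CuI (6 mol %), Et3N, THF, 70 °C (sealed tube)
Reagents that add atoms: none
Why: Sonogashira coupling of an aryl bromide; the silyl cap prevents double coupling, and ketone and acetal are inert to the amine medium.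

Step 8
Reactants: 12 8-(methoxymethoxy)-2,2-dimethyl-6-[(trimethylsilyl)ethynyl]chroman-4-one
Product: 13 6-ethynyl-8-(methoxymethoxy)-2,2-dimethylchroman-4-one
Conditions: K2CO3 (cat.), MeOH, rt
Reagents that add atoms: none
Why: Base-catalysed methanolysis of the alkynyl C–Si bond; the conditions are too mild to harm the chromanone or the acetal.

Step 9
Reactants: 3 2-iodo-3,5-bis(methoxymethoxy)phenol; 13 6-ethynyl-8-(methoxymethoxy)-2,2-dimethylchroman-4-one; 14 carbon monoxide
Product: 17 5,7-bis(methoxymethoxy)-2-[8-(methoxymethoxy)-2,2-dimethyl-4-oxochroman-6-yl]-4H-chromen-4-one, via ortho-hydroxyaryl ynone 15 (not isolated), via diethylamino enone 16 (not isolated)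
Conditions: PdCl2(PPh3)2 (5 mol %), Et2NH, CO (20 bar), 120 °C
Reagents that add atoms: none
Why: Zerovalent palladium, formed in situ from PdCl2(PPh3)2, inserts into the C–I bond of 3, the electron-rich arylpalladium takes up CO under pressure to give an aroylpalladium iodide, and this couples with the amine-activated terminal alkyne 13 to give ynone 15 (C4a–C4 and C4–C3 formed). Diethylamine then adds in conjugate fashion to 15 to give enaminone 16, and the hydrogen-bonded phenol attacks the same β-carbon and expels the amine (O1–C2 formed). The closest known reaction type is the palladium-catalysed carbonylative annulation of ortho-iodophenols with terminal alkynes in a secondary amine to give flavones and chromones, applied here to a doubly ortho-substituted iodide and an alkyne that carries a ketone. Ring C closes in the 6-endo mode, as an addition–elimination at the β-carbon of 16 (6-endo-trig, or 6-endo-dig counted from 15). The 5-exo attack at the α-carbon is bypassed because the amine, not the phenoxide, is the first nucleophile to reach the triple bond. No stereocentre is formed. The step needs CO insertion to outrun direct alkynylation and alkyne capture of the aroylpalladium to outrun capture by the amine; CO pressure, the electron-rich aryl group and a slight excess of 13 should secure this. Acetals, ketone and free phenol are all compatible with the weakly basic medium.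

Step 10
Reactants: 17 5,7-bis(methoxymethoxy)-2-[8-(methoxymethoxy)-2,2-dimethyl-4-oxochroman-6-yl]-4H-chromen-4-one
Product: 18 (2S)-2-[4-hydroxy-8-(methoxymethoxy)-2,2-dimethylchroman-6-yl]-5,7-bis(methoxymethoxy)chroman-4-ol (both carbinol carbons of unspecified configuration)
Conditions: Ru(cod)(2-methylallyl)2 (5 mol %), 1,3-bis[1-(naphthalen-1-yl)ethyl]-4,5-dihydroimidazolium tetrafluoroborate (single antipode, 10 mol %), KOt-Bu (15 mol %), hexane, 70 °C; then 17, toluene, H2 (100 bar), 25 °C, to full uptake
Reagents that add atoms: none
Why: Ruthenium–N-heterocyclic carbene catalysed asymmetric hydrogenation of the flavone C2=C3 bond; the C2-symmetric carbene distinguishes the two faces of the flat pyranone and should deliver hydrogen to C2 to give the 2S configuration, and running on to the carbinols protects C2 against base-induced ring opening, while the carbinol configurations do not matter because both are oxidised in step 11.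

Step 11
Reactants: 18 (2S)-2-[4-hydroxy-8-(methoxymethoxy)-2,2-dimethylchroman-6-yl]-5,7-bis(methoxymethoxy)chroman-4-ol
Product: 19 (2S)-5,7-bis(methoxymethoxy)-2-[8-(methoxymethoxy)-2,2-dimethyl-4-oxochroman-6-yl]chroman-4-one
Conditions: Dess–Martin periodinane (3 equiv), pyridine, CH2Cl2, 0 °C → rt
Reagents that add atoms: none
Why: Dess–Martin oxidation of two benzylic secondary alcohols to aryl ketones; the buffered, base-free medium should leave the acetals and the C2 centre untouched, and material left at the ketone level in step 10 converges on the same product.

Step 12
Reactants: 19 (2S)-5,7-bis(methoxymethoxy)-2-[8-(methoxymethoxy)-2,2-dimethyl-4-oxochroman-6-yl]chroman-4-one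
Product: 20 (2S)-5,7-dihydroxy-2-(8-hydroxy-2,2-dimethyl-4-oxochroman-6-yl)chroman-4-one (CNP0303522.1)
Conditions: HCl (3 M aq.), MeOH, 50 °C
Reagents that add atoms: none
Why: Acid-catalysed acetal methanolysis of three aryl methoxymethyl ethers; acid rather than base is used because ring C opens under base, and both pyranone rings are stable to dilute acid.

## Compound list

1 | phloroglucinol (benzene-1,3,5-triol) | Oc1cc(O)cc(O)c1 | starting material
2 | 3,5-bis(methoxymethoxy)phenol | COCOc1cc(O)cc(OCOC)c1 | intermediate
3 | 2-iodo-3,5-bis(methoxymethoxy)phenol | COCOc1cc(O)c(I)c(OCOC)c1 | intermediate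
4 | 1-(2-hydroxy-3-methoxyphenyl)ethanone | CC(=O)c1cccc(OC)c1O | starting material
5 | 1-(5-bromo-2-hydroxy-3-methoxyphenyl)ethanone | CC(=O)c1cc(Br)cc(OC)c1O | intermediate
6 | acetone | CC(C)=O | starting material
7 | 1-(5-bromo-2-hydroxy-3-methoxyphenyl)-3-methylbut-2-en-1-one | CC(C)=CC(=O)c1cc(Br)cc(OC)c1O | intermediate (not isolated)
8 | 6-bromo-8-methoxy-2,2-dimethylchroman-4-one | CC1(C)CC(=O)c2cc(Br)cc(OC)c2O1 | intermediate
9 | 6-bromo-8-hydroxy-2,2-dimethylchroman-4-one | CC1(C)CC(=O)c2cc(Br)cc(O)c2O1 | intermediate
10 | 6-bromo-8-(methoxymethoxy)-2,2-dimethylchroman-4-one | CC1(C)CC(=O)c2cc(Br)cc(OCOC)c2O1 | intermediate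
11 | ethynyltrimethylsilane | C#C[Si](C)(C)C | starting material
12 | 8-(methoxymethoxy)-2,2-dimethyl-6-[(trimethylsilyl)ethynyl]chroman-4-one | CC1(C)CC(=O)c2cc(C#C[Si](C)(C)C)cc(OCOC)c2O1 | intermediate
13 | 6-ethynyl-8-(methoxymethoxy)-2,2-dimethylchroman-4-one | CC1(C)CC(=O)c2cc(C#C)cc(OCOC)c2O1 | intermediate
14 | carbon monoxide | [C-]#[O+] | starting material
15 | 1-[2-hydroxy-4,6-bis(methoxymethoxy)phenyl]-3-[8-(methoxymethoxy)-2,2-dimethyl-4-oxochroman-6-yl]prop-2-yn-1-one | CC1(C)CC(=O)c2cc(C#CC(=O)c3c(O)cc(OCOC)cc3OCOC)cc(OCOC)c2O1 | intermediate (not isolated)
16 | 3-(diethylamino)-1-[2-hydroxy-4,6-bis(methoxymethoxy)phenyl]-3-[8-(methoxymethoxy)-2,2-dimethyl-4-oxochroman-6-yl]prop-2-en-1-one (alkene geometry unspecified) | CCN(CC)C(=CC(=O)c1c(O)cc(OCOC)cc1OCOC)c1cc(OCOC)c2OC(C)(C)CC(=O)c2c1 | intermediate (not isolated)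
17 | 5,7-bis(methoxymethoxy)-2-[8-(methoxymethoxy)-2,2-dimethyl-4-oxochroman-6-yl]-4H-chromen-4-one | CC1(C)CC(=O)c2cc(-c3cc(=O)c4c(OCOC)cc(OCOC)cc4o3)cc(OCOC)c2O1 | intermediate
18 | (2S)-2-[4-hydroxy-8-(methoxymethoxy)-2,2-dimethylchroman-6-yl]-5,7-bis(methoxymethoxy)chroman-4-ol (carbinol carbons unspecified) | CC1(C)CC(O)c2cc([C@@H]3CC(O)c4c(OCOC)cc(OCOC)cc4O3)cc(OCOC)c2O1 | intermediate
19 | (2S)-5,7-bis(methoxymethoxy)-2-[8-(methoxymethoxy)-2,2-dimethyl-4-oxochroman-6-yl]chroman-4-one | CC1(C)CC(=O)c2cc([C@@H]3CC(=O)c4c(OCOC)cc(OCOC)cc4O3)cc(OCOC)c2O1 | intermediate
20 | (2S)-5,7-dihydroxy-2-(8-hydroxy-2,2-dimethyl-4-oxochroman-6-yl)chroman-4-one (CNP0303522.1) | CC1(C)CC(=O)c2cc([C@@H]3CC(=O)c4c(O)cc(O)cc4O3)cc(O)c2O1 | target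

## Step count and risks

Total: 12 steps (2 to iodophenol 3, 6 to alkyne 13, the key step, 3 after it). Longest linear sequence: 10 steps, from 4 to 20 (steps 3 to 12).

**Step 9 (key step).** Oxidative addition at the electron-rich, doubly ortho-substituted C–I bond may be slow. Direct alkynylation without CO uptake, capture of the aroylpalladium by the amine solvent, or oxidative dimerisation of the alkyne could then take over. If the amine relay is slow, closure at the α-carbon could also compete. The fallback separates coupling from ring closure and sets out from 3 and 13. Acetylation of 3 (Ac2O, pyridine) gives 2-iodo-3,5-bis(methoxymethoxy)phenyl acetate F1. Carbonylative Sonogashira coupling of F1 with 13 (PdCl2(PPh3)2, Et3N, CO at 1 to 5 bar, THF, 25 to 50 °C) has no secondary amine and no free phenol, so neither amide formation nor early cyclisation can occur. It should give 2-{3-[8-(methoxymethoxy)-2,2-dimethyl-4-oxochroman-6-yl]prop-2-ynoyl}-3,5-bis(methoxymethoxy)phenyl acetate F2, which is isolated. Treatment of F2 with Et2NH in EtOH at room temperature removes the acetyl group and triggers the amine-relayed 6-endo closure. The route is rejoined at 17.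

**Step 10.** Facial selectivity may be poor on a flavone with a 5-alkoxy group and a second ketone that can bind ruthenium. The alkoxide may also open ring C at the flavanone stage before the carbonyl is reduced, and hydrogenation of the opened chain would lose material. The fallback replaces catalyst control by resolution and sets out from 17. The same hydrogenation with an achiral saturated carbene precursor (1,3-dimesityl-4,5-dihydroimidazolium chloride), followed by step 11, gives racemic 5,7-bis(methoxymethoxy)-2-[8-(methoxymethoxy)-2,2-dimethyl-4-oxochroman-6-yl]chroman-4-one F3. F3 is resolved by preparative chromatography on a polysaccharide-based chiral stationary phase. The unwanted half is returned to F3 by a trace of amine base through reversible opening of ring C and is resolved again. The route is rejoined at 19.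

**Step 2.** Iodination may go to the position para to the hydroxyl, between the two acetal oxygens, and this very electron-rich ring may take up a second iodine. The fallback fixes the site by directed metalation and sets out from 2. Carbamoylation (ClCONEt2, K2CO3, MeCN, reflux) gives 3,5-bis(methoxymethoxy)phenyl N,N-diethylcarbamate F4. Lithiation (s-BuLi, TMEDA, THF, −78 °C) is directed by the carbamate, the strongest directing group present, to the carbon between the carbamate and an acetal oxygen. An I2 quench at −78 °C gives 2-iodo-3,5-bis(methoxymethoxy)phenyl N,N-diethylcarbamate F5. Hydrolysis (KOH, EtOH–H2O, reflux) frees the phenol, and the route is rejoined at 3.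

**Step 5.** BBr3 may cleave the tertiary alkyl–oxygen bond of ring B in competition with the O-methyl bond. HBr could then add to the opened enone and reclosure could be incomplete. The fallback demethylates before the ring exists and sets out from 5. BBr3 (CH2Cl2, −78 → 0 °C) gives 1-(5-bromo-2,3-dihydroxyphenyl)ethanone F6. Formation of the dianion (NaH, 2.2 equiv, DMF, 0 °C) and addition of MOMCl (1.0 equiv) should alkylate the non-chelated 3-oxide, giving 1-[5-bromo-2-hydroxy-3-(methoxymethoxy)phenyl]ethanone F7. Kabbe condensation of F7 with acetone 6 under the conditions of step 4 closes the ring, and the route is rejoined at 10.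

## Further compounds

F1 | step 9 | 2-iodo-3,5-bis(methoxymethoxy)phenyl acetate | CC(=O)Oc1cc(OCOC)cc(OCOC)c1I
F2 | step 9 | 2-{3-[8-(methoxymethoxy)-2,2-dimethyl-4-oxochroman-6-yl]prop-2-ynoyl}-3,5-bis(methoxymethoxy)phenyl acetate | CC(=O)Oc1cc(OCOC)cc(OCOC)c1C(=O)C#Cc1cc(OCOC)c2OC(C)(C)CC(=O)c2c1
F3 | step 10 | racemic 5,7-bis(methoxymethoxy)-2-[8-(methoxymethoxy)-2,2-dimethyl-4-oxochroman-6-yl]chroman-4-one | CC1(C)CC(=O)c2cc(C3CC(=O)c4c(OCOC)cc(OCOC)cc4O3)cc(OCOC)c2O1
F4 | step 2 | 3,5-bis(methoxymethoxy)phenyl N,N-diethylcarbamate | CCN(CC)C(=O)Oc1cc(OCOC)cc(OCOC)c1
F5 | step 2 | 2-iodo-3,5-bis(methoxymethoxy)phenyl N,N-diethylcarbamate | CCN(CC)C(=O)Oc1cc(OCOC)cc(OCOC)c1I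
F6 | step 5 | 1-(5-bromo-2,3-dihydroxyphenyl)ethanone | CC(=O)c1cc(Br)cc(O)c1O
F7 | step 5 | 1-[5-bromo-2-hydroxy-3-(methoxymethoxy)phenyl]ethanone | CC(=O)c1cc(Br)cc(OCOC)c1O
A1 | alternative 1 | (2S)-2-[8-(methoxymethoxy)-2,2-dimethyl-4-oxochroman-6-yl]-7-methyl-2,3-dihydro-4H,5H-pyrano[4,3-b]pyran-4,5-dione | CC1(C)CC(=O)c2cc([C@@H]3CC(=O)C4=C(O3)C=C(C)OC4=O)cc(OCOC)c2O1
A2 | alternative 1 | dehydroacetic acid (3-acetyl-4-hydroxy-6-methyl-2H-pyran-2-one) | CC(=O)C1=C(O)C=C(C)OC1=O
A3 | alternative 1 | 8-(methoxymethoxy)-2,2-dimethyl-4-oxochroman-6-carbaldehyde | CC1(C)CC(=O)c2cc(C=O)cc(OCOC)c2O1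
A4 | alternative 1 | (2S)-5,7-dihydroxy-2-[8-(methoxymethoxy)-2,2-dimethyl-4-oxochroman-6-yl]chroman-4-one | CC1(C)CC(=O)c2cc([C@@H]3CC(=O)c4c(O)cc(O)cc4O3)cc(OCOC)c2O1
A5 | alternative 2 | methyl (3S)-3-[8-(benzyloxy)-2,2-dimethyl-4-oxochroman-6-yl]-3-hydroxypropanoate | COC(=O)C[C@H](O)c1cc(OCc2ccccc2)c2OC(C)(C)CC(=O)c2c1
A6 | alternative 2 | 3,5-bis(benzyloxy)-2-(trimethylsilyl)phenyl trifluoromethanesulfonate | C[Si](C)(C)c1c(OCc2ccccc2)cc(OCc2ccccc2)cc1OS(=O)(=O)C(F)(F)F
A7 | alternative 2 | (2S)-5,7-bis(benzyloxy)-2-[8-(benzyloxy)-2,2-dimethyl-4-oxochroman-6-yl]chroman-4-one | CC1(C)CC(=O)c2cc([C@@H]3CC(=O)c4c(OCc5ccccc5)cc(OCc5ccccc5)cc4O3)cc(OCc6ccccc6)c2O1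
A8 | alternative 3 | 5-(tert-butyldimethylsilyloxy)-3-(trimethylsilyloxy)-2-[1-(trimethylsilyloxy)vinyl]cyclohex-2-en-1-one | C=C(O[Si](C)(C)C)C1=C(O[Si](C)(C)C)CC(O[Si](C)(C)C(C)(C)C)CC1=O
A9 | alternative 3 | (2S)-7-(tert-butyldimethylsilyloxy)-2-[8-(methoxymethoxy)-2,2-dimethyl-4-oxochroman-6-yl]-2,3,7,8-tetrahydro-4H-chromene-4,5(6H)-dione (either C7 epimer) | CC1(C)CC(=O)c2cc([C@@H]3CC(=O)C4=C(O3)CC(O[Si](C)(C)C(C)(C)C)CC4=O)cc(OCOC)c2O1
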